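A small charge of free catalyst, 1 mol% on 2 mM of substrate at 35 °C, turned substrate into target in Wednesday's run, and those readings are what I have for the four new flasks.

| flask | substrate | free catalyst | temperature | remark | time |
|---|---|---|---|---|---|
| Wednesday's | 2 mM | 1 mol% | 35 °C | run made earlier |  |
| west | 2.0 mM | 2 mol% | 35 °C |  | 5.0 min |
| north-west | 2.0 mM | 2 mol% | 85 °C |  | 5.0 min |
| south | 2.0 mM | 2 mol% |  | at 85 °C until 2.5 min, from then on at 35 °C | 5.0 min |
| south-east | 2.0 mM | 2 mol% | 60 °C |  | 5.0 min |

Wednesday's run (percent of the substrate charged)

| time / s | target / % |
|---|---|
| 10.0 | 25 |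
| 12.0 | 31 |
| 20.0 | 45 |
| 30.0 | 53 |
| 50.0 | 62 |
| 60.0 | 66 |

(scatter of a reading: 1.5 percentage points)

- the earlier runs do not show what temperature does; that part of a forecast is a guess
- no earlier run changes the charge of free catalyst; that part of a forecast is a guess

* the flask with the highest amount of target, in percent of the substrate charged ("all alike" if they lie within 1.5 percentage points) (west / north-west / south / south-east / all alike)
* final target, as a percentage of the substrate charged, in west
* final target, as a percentage of the substrate charged, in north-west
* final target, as a percentage of the substrate charged, in south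
* final target, as a percentage of the substrate charged, in south-east

I work with f, the fraction of the charge not yet target, and not with the target made. The bench rule is pseudo-first-order: f falls by the same factor in each equal time, so k = ln(1/f)/t should come out alike at every reading. The first reading gives 0.0288 s⁻¹, which is a half-life of 24.1 s. West's 5.0 min would then be 12.4 half-lives, and hardly any of the charge would stay unturned.

The last reading shows the border of that rule. The rule gives f = 17.8% there, but the reading gives 34.0%, which is more by 16 percentage points, against a scatter of 1.5 points. The apparent constant k from the last reading is 0.0180 s⁻¹, lower by a factor of 1.60. West's time also lies 5.00 times beyond that reading. So I refuse the rule's near-complete figure for west and name no firm number, since west runs at 2 mol% of free catalyst against Wednesday's 1 mol%, and what that change does is a guess. What I watch is k at each sampling.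

The forecast does commit: 80% in west, 72% in north-west, 77% in south, 77% in south-east, with west highest, on the ground that “Five minutes is long, so all flasks should reach their limit”.

The flasks give 65.6% in west, 0.00780% in north-west, 0.695% in south and 23.3% in south-east, so west stands highest.

    2 free catalyst → spent catalyst (k = 437 L mol⁻¹ s⁻¹, Ea = 36.0 kJ mol⁻¹)
    substrate ⇌ target (K = 3.50, k = 0.396 s⁻¹, Ea = 85.0 kJ mol⁻¹, ΔH = 5.00 kJ mol⁻¹)
    substrate ⇌ isomer of the product (K = 0.0732, k = 0.103 s⁻¹, Ea = 85.0 kJ mol⁻¹, ΔH = 11.0 kJ mol⁻¹)
    substrate → uncatalysed product (k = 0.0183 s⁻¹, Ea = 86.0 kJ mol⁻¹)
    (constants at 60 °C)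

In west at 5.0 min, f is 34.4%, made up of substrate at 21.0%, uncatalysed product at 12.2% and isomer of the product at 1.12%, and k is 0.003560 s⁻¹, lower than Wednesday's last value by a factor of 5.06. The neighbour, the same flask as west read at 8.0 min, gives target 61.6%, so its f has risen to 38.4% and its k is 0.001994 s⁻¹, lower again. In that neighbour, uncatalysed product stands at 17.6%.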